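The oxolane ring of the target (O1, C2–C5) carries a C9–C3–C4–C9′ chain that is a trans-2,3-disubstituted butane-1,4-diol, in other words a reduced butenolide. The plan rests on disconnecting C2–C3 and C4–C5. In one flask a lithiated syringyl dithiane (C2 as acyl anion) adds to the β-carbon of an enantiopure 5-menthyloxybutenolide. The enolate so formed is intercepted at the α-carbon by O-benzylsyringaldehyde (C5). The single acetal stereocentre relays its configuration to C3 and then to C4. The precursors are thus a crystalline chiral butenolide, an aryl dithiane and its parent aldehyde. Reduction, silylation, unmasking and reductive hemiketal closure then complete the all-trans ring.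

Key step: step 5

Remark on the chemistry: the target is the C2-symmetric all-trans (2S,3R,4R,5S) isomer; target numbering is O1, aryl-bearing C2 and C5, C3–C9H2OH and C4–C9′H2OH; the aldol carbinol is drawn in the (S) form that maps onto C5, and any (R) epimer formed beside it is carried along and converges in step 9.

Abbreviations: Ar = 4-(benzyloxy)-3,5-dimethoxyphenyl; Men = (1R,2S,5R)-2-isopropyl-5-methylcyclohexyl; TBDPS = tert-butyldiphenylsilyl.

Step 1
Reactants: 1 furfural
Product: 2 5-hydroxyfuran-2(5H)-one (racemic, labile hemiacetal)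
Conditions: O2, hν (visible), rose bengal (cat.), MeOH, 0–20 °C
Reagents that add atoms: dioxygen, O=O
Why: Dye-sensitised singlet-oxygen [4+2] cycloaddition (photo-oxygenation of a furan) gives a 2,5-endoperoxide that methanol fragments at the formyl group, leaving the γ-hydroxybutenolide, whose hemiacetal centre is labile and needs no control.

Step 2
Reactants: 2 5-hydroxyfuran-2(5H)-one; 3 (−)-menthol
Product: 5 (5R)-5-[(1R,2S,5R)-2-isopropyl-5-methylcyclohexyl]oxyfuran-2(5H)-one, via C5-epimeric acetal mixture 4 (not isolated)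
Conditions: camphorsulfonic acid (cat.), toluene, reflux, azeotropic removal of H2O; crystallisation from hexane, −20 °C; mother liquor re-equilibrated with cat. acid and recrystallised
Reagents that add atoms: none
Why: Acid-catalysed acetalisation of the hemiacetal with the chiral alcohol gives both C5 epimers, which interconvert through the oxocarbenium ion under the same acid, so crystallisation of the less soluble (5R)-epimer with re-equilibration of the liquor (crystallisation-driven epimerisation) sets the acetal centre.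

Step 3
Reactants: 6 syringaldehyde
Product: 7 4-(benzyloxy)-3,5-dimethoxybenzaldehyde
Conditions: BnBr, K2CO3, DMF, 60 °C
Reagents that add atoms: benzyl bromide, BrCc1ccccc1
Why: Williamson ether synthesis on the acidic phenol, with warm DMF overcoming the hindrance of the two ortho methoxy groups while the aldehyde is inert to carbonate.

Step 4
Reactants: 7 4-(benzyloxy)-3,5-dimethoxybenzaldehyde; 8 propane-1,3-dithiol
Product: 9 2-[4-(benzyloxy)-3,5-dimethoxyphenyl]-1,3-dithiane
Conditions: BF3·OEt2 (cat.), CH2Cl2, 0 °C → rt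
Reagents that add atoms: none
Why: Lewis-acid-catalysed dithioacetalisation of an aromatic aldehyde leaves aryl methyl and benzyl ethers untouched and turns the future C2 into an acyl-anion equivalent (umpolung).

Step 5
Reactants: 9 2-[4-(benzyloxy)-3,5-dimethoxyphenyl]-1,3-dithiane; 5 (5R)-5-menthyloxyfuran-2(5H)-one; 7 4-(benzyloxy)-3,5-dimethoxybenzaldehyde
Product: 13 (3S,4R,5R)-3-[(S)-Ar(hydroxy)methyl]-4-(2-Ar-1,3-dithian-2-yl)-5-(MenO)oxolan-2-one, via 2-lithio-1,3-dithiane 10 (not isolated), via lithium lactone enolate 11 (not isolated), via lithium aldolate 12 (not isolated)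
Conditions: n-BuLi (1.05 equiv), THF, −78 → −30 °C; 5, THF, −78 °C; 7, THF, −78 °C; AcOH/THF quench at −78 °C
Reagents that add atoms: none
Why: n-BuLi removes the sulfur- and aryl-stabilised proton of 9, the soft carbanion 10 adds in a Michael reaction to the β-carbon of 5 (butenolide C4, target C3) to form C2–C3 and enolate 11, and 11 then adds through its α-carbon (butenolide C3, target C4) to aldehyde 7 in an aldol reaction that forms C4–C5. The closest known reaction type is the tandem conjugate addition–electrophile trapping of lithiated aryl dithioacetals on butenolides, as practised for lignan lactones. No ring is closed; two C–C bonds are made on the intact lactone ring. Target C3 is controlled by the acetal centre, whose menthyloxy group shields one face of the flat butenolide so that the nucleophile enters anti; target C4 is controlled by the very bulky new dithianyl group, which sends the aldehyde to the opposite face and gives the 3,4-trans lactone; the carbinol C5 is only weakly controlled by the aldol transition state, and its epimers need not be separated. The step needs 1,4- over 1,2-addition, secured by the delocalised anion and the poorly electrophilic lactone carbonyl, and it needs trapping without retro-aldol or enolate equilibration, secured by working and quenching at −78 °C.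

Step 6
Reactants: 13 aldol lactone
Product: 14 (2R,3R)-2-[(S)-Ar(hydroxy)methyl]-3-(2-Ar-1,3-dithian-2-yl)butane-1,4-diol
Conditions: LiAlH4 (excess), THF, 0 °C → rt; H2O/aq. NaOH work-up
Reagents that add atoms: none
Why: Hydride reduction of the acetal-lactone opens the ring to a hemiacetal alkoxide that expels menthoxide, and the liberated aldehyde is reduced too, so C9 and C9′ both end as CH2OH while the dithiane (which shields C2 at the ketone level), the benzyl ethers and all three stereocentres persist.

Step 7
Reactants: 14 triol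
Product: 15 1,4-bis-O-TBDPS ether of 14 with the (S)-benzylic hydroxyl left free
Conditions: TBDPSCl (2.2 equiv), imidazole, DMF, 0 °C → rt
Reagents that add atoms: tert-butyl(chloro)diphenylsilane, CC(C)(C)[Si](Cl)(c1ccccc1)c1ccccc1
Why: Sterically discriminating silylation, in which the bulky chlorosilane takes the two primary hydroxyls far faster than the hindered secondary benzylic one, and the acid-robust silyl ethers later keep O9 and O9′ from competing for the benzylic carbons.

Step 8
Reactants: 15 bis-silyl ether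
Product: 17 (3R,4R,5S)-2,5-di-Ar-3,4-bis(TBDPSO-methyl)oxolan-2-ol (C2 anomer mixture), via open γ-hydroxy ketone 16 (not isolated)
Conditions: MeI (excess), CaCO3, MeCN–THF–H2O, 40 °C
Reagents that add atoms: water, O
Why: In this alkylative dithioacetal hydrolysis S-methylation makes sulfur a leaving group and water captures the thionium ion in a CaCO3-buffered neutral medium that avoids epimerisation at C3, β-elimination of the silyloxy group and loss of silyl or benzyl ethers; the γ-hydroxy ketone then closes 5-exo-trig through O5 with retention at C5.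

Step 9
Reactants: 17 cyclic hemiketal
Product: 19 (2S,3R,4R,5S)-2,5-di-Ar-3,4-bis(TBDPSO-methyl)oxolane, via cyclic oxocarbenium ion 18 (not isolated)
Conditions: BF3·OEt2 (2.5 equiv), CH2Cl2, −78 → −20 °C; re-cool to −78 °C, Et3SiH (5 equiv); aq. NaHCO3 quench cold
Reagents that add atoms: none
Why: This is a reductive deoxygenation of a cyclic hemiketal (Lewis-acid ionisation, then ionic hydrogenation): BF3·OEt2 gives the aryl-conjugated ion 18, whose C5–O bond can break and re-form through the alkoxy-stabilised benzylic cation so that any C5 epimer relaxes to 4,5-trans while the other arene is deactivated against Friedel–Crafts closure by the C2 carbonyl or oxocarbenium group, and Et3SiH, added only afterwards, delivers hydride to the inside face of the envelope in which the C3, C4 and C5 substituents are pseudo-equatorial, setting C2 as (S) with its aryl group trans to C9.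

Step 10
Reactants: 19 bis-silyl oxolane
Product: 20 [(2S,3R,4R,5S)-2,5-di-Ar-oxolane-3,4-diyl]dimethanol
Conditions: Bu4NF, AcOH, THF, rt → 40 °C
Reagents that add atoms: none
Why: Fluoride-mediated desilylation driven by the strong Si–F bond, run while the phenols are still benzylated so that no phenoxide can open the benzylic ether ring, and touching no stereocentre.

Step 11
Reactants: 20 bis-benzyl ether diol
Product: 21 huazhongilexin, (2S,3R,4R,5S)-2,5-bis(4-hydroxy-3,5-dimethoxyphenyl)-3,4-bis(hydroxymethyl)oxolane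
Conditions: H2 (1 atm), 10% Pd/C, EtOAc–EtOH, rt, stopped after uptake of 2 equiv H2
Reagents that add atoms: none
Why: Catalytic hydrogenolysis cleaves the unhindered primary O–CH2Ph bonds of the aryl benzyl ethers much faster than the crowded secondary ring C–O bonds in a neutral solvent, so the phenols are freed without ring opening or epimerisation.

Compound list
1 | furfural | O=Cc1ccco1 | starting material
2 | 5-hydroxyfuran-2(5H)-one | O=C1OC(O)C=C1 | intermediate
3 | (−)-menthol, (1R,2S,5R) | C[C@@H]1CC[C@H]([C@@H](C1)O)C(C)C | starting material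
4 | 5-menthyloxyfuran-2(5H)-one, mixture of C5 epimers | O=C1OC(O[C@@H]2C[C@H](C)CC[C@H]2C(C)C)C=C1 | intermediate
5 | (5R)-5-[(1R,2S,5R)-menthyloxy]furan-2(5H)-one | O=C1O[C@@H](O[C@@H]2C[C@H](C)CC[C@H]2C(C)C)C=C1 | intermediate
6 | syringaldehyde | COc1cc(C=O)cc(OC)c1O | starting material
7 | 4-(benzyloxy)-3,5-dimethoxybenzaldehyde | COc1cc(C=O)cc(OC)c1OCc1ccccc1 | intermediate
8 | propane-1,3-dithiol | SCCCS | starting material
9 | 2-[4-(benzyloxy)-3,5-dimethoxyphenyl]-1,3-dithiane | COc1cc(C2SCCCS2)cc(OC)c1OCc1ccccc1 | intermediate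
10 | 2-lithio-2-[4-(benzyloxy)-3,5-dimethoxyphenyl]-1,3-dithiane | [Li]C1(SCCCS1)c1cc(OC)c(OCc2ccccc2)c(OC)c1 | intermediate
11 | lithium enolate of (4R,5R)-4-(2-Ar-1,3-dithian-2-yl)-5-menthyloxyoxolan-2-one | [Li]OC1=C[C@@H](C2(SCCCS2)c2cc(OC)c(OCc3ccccc3)c(OC)c2)[C@H](O[C@@H]2C[C@H](C)CC[C@H]2C(C)C)O1 | intermediate
12 | lithium alkoxide of 13 | O=C1O[C@@H](O[C@@H]2C[C@H](C)CC[C@H]2C(C)C)[C@H](C2(SCCCS2)c2cc(OC)c(OCc3ccccc3)c(OC)c2)[C@H]1[C@H](O[Li])c1cc(OC)c(OCc2ccccc2)c(OC)c1 | intermediate
13 | (3S,4R,5R)-3-[(S)-Ar(hydroxy)methyl]-4-(2-Ar-1,3-dithian-2-yl)-5-[(1R,2S,5R)-menthyloxy]oxolan-2-one | O=C1O[C@@H](O[C@@H]2C[C@H](C)CC[C@H]2C(C)C)[C@H](C2(SCCCS2)c2cc(OC)c(OCc3ccccc3)c(OC)c2)[C@H]1[C@H](O)c1cc(OC)c(OCc2ccccc2)c(OC)c1 | intermediate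
14 | (2R,3R)-2-[(S)-Ar(hydroxy)methyl]-3-(2-Ar-1,3-dithian-2-yl)butane-1,4-diol | OC[C@H](C1(SCCCS1)c1cc(OC)c(OCc2ccccc2)c(OC)c1)[C@H](CO)[C@H](O)c1cc(OC)c(OCc2ccccc2)c(OC)c1 | intermediate
15 | 1,4-bis-O-TBDPS ether of 14, benzylic OH free | CC(C)(C)[Si](c1ccccc1)(c1ccccc1)OC[C@H](C1(SCCCS1)c1cc(OC)c(OCc2ccccc2)c(OC)c1)[C@H](CO[Si](c1ccccc1)(c1ccccc1)C(C)(C)C)[C@H](O)c1cc(OC)c(OCc2ccccc2)c(OC)c1 | intermediate
16 | (2R,3R,4S)-1,4-di-Ar-2,3-bis(TBDPSO-methyl)-4-hydroxybutan-1-one | CC(C)(C)[Si](c1ccccc1)(c1ccccc1)OC[C@H](C(=O)c1cc(OC)c(OCc2ccccc2)c(OC)c1)[C@H](CO[Si](c1ccccc1)(c1ccccc1)C(C)(C)C)[C@H](O)c1cc(OC)c(OCc2ccccc2)c(OC)c1 | intermediate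
17 | (3R,4R,5S)-2,5-di-Ar-3,4-bis(TBDPSO-methyl)oxolan-2-ol, C2 anomers | CC(C)(C)[Si](c1ccccc1)(c1ccccc1)OC[C@H]1[C@H](CO[Si](c2ccccc2)(c2ccccc2)C(C)(C)C)[C@@H](c2cc(OC)c(OCc3ccccc3)c(OC)c2)OC1(O)c1cc(OC)c(OCc2ccccc2)c(OC)c1 | intermediate
18 | (3R,4R,5S) cyclic O1=C2 oxocarbenium ion from 17, hydroxytrifluoroborate salt | CC(C)(C)[Si](c1ccccc1)(c1ccccc1)OC[C@H]1[C@H](CO[Si](c2ccccc2)(c2ccccc2)C(C)(C)C)[C@@H](c2cc(OC)c(OCc3ccccc3)c(OC)c2)[O+]=C1c1cc(OC)c(OCc2ccccc2)c(OC)c1.O[B-](F)(F)F | intermediate
19 | (2S,3R,4R,5S)-2,5-di-Ar-3,4-bis(TBDPSO-methyl)oxolane | CC(C)(C)[Si](c1ccccc1)(c1ccccc1)OC[C@H]1[C@H](CO[Si](c2ccccc2)(c2ccccc2)C(C)(C)C)[C@@H](c2cc(OC)c(OCc3ccccc3)c(OC)c2)O[C@@H]1c1cc(OC)c(OCc2ccccc2)c(OC)c1 | intermediate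
20 | [(2S,3R,4R,5S)-2,5-di-Ar-oxolane-3,4-diyl]dimethanol | OC[C@H]1[C@H](CO)[C@@H](c2cc(OC)c(OCc3ccccc3)c(OC)c2)O[C@@H]1c1cc(OC)c(OCc2ccccc2)c(OC)c1 | intermediate
21 | huazhongilexin | COc1cc([C@H]2O[C@H](c3cc(OC)c(O)c(OC)c3)[C@@H](CO)[C@@H]2CO)cc(OC)c1O | target

Total step count: 11.

Longest linear sequence: 9 steps (3, 4, 5–11 from syringaldehyde; equally 1, 2, 5–11 from furfural).

Steps most likely to fail

Step 5.
- **What may go wrong:** The conjugate addition may be incomplete, so that residual carbanion attacks the aldehyde directly. A proton may reach the enolate before the aldehyde arrives. Retro-aldol cleavage may occur during the quench.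
- **Fallback (two separate operations instead of the tandem):** It sets out from 9 (with 5). Only the Michael addition is run (n-BuLi, THF, −78 °C) and enolate 11 is protonated cold with AcOH. Purification gives the conjugate adduct (4R,5R)-4-(2-Ar-1,3-dithian-2-yl)-5-[(1R,2S,5R)-menthyloxy]oxolan-2-one F1. In a second flask F1 is deprotonated with LiN(iPr)2 (THF, −78 °C), which regenerates 11 free of 10, and 7 is added. The aldol again occurs anti to the dithianyl group, and the sequence comes back to the route at 13.

Step 9.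
- **What may go wrong:** The facial bias of hydride delivery may be too small. Equilibration at C5 may be slow, because the twisted trialkoxyaryl group stabilises the cation only moderately. The oxocarbenium ion may lose a proton next to the silyloxymethyl group. The ring-opened benzylic cation may be over-reduced.
- **Fallback (ring closure by etherification instead of hemiketal reduction):** It sets out from 17, which is reduced through its open form with NaBH4 (THF–MeOH, 0 °C). This gives the 1,4-diol (1S,2R,3R)-1,4-di-Ar-2,3-bis(TBDPSO-methyl)butane-1,4-diol (C4 carbinol as a mixture) F2. A catalytic amount of p-TsOH in CH2Cl2 (0 °C → rt) then effects an ionising SN1 cyclodehydration. Either benzylic carbon can ionise and re-close in this step until the least crowded all-trans ring is reached. The sequence comes back to the route at 19.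

Step 8.
- **What may go wrong:** S-alkylation may be sluggish at a dithiane crowded by two TBDPS groups. The lipophilic substrate may dissolve poorly in the aqueous medium. Epimerisation or β-elimination may occur at the open ketone stage.
- **Fallback (unmasking before reduction and silylation):** It sets out from 13. The dithiane is removed on the compact lactone with HgO and BF3·OEt2 in aqueous THF at rt. This gives the keto lactone (3S,4R,5R)-3-[(S)-Ar(hydroxy)methyl]-4-(Ar-carbonyl)-5-[(1R,2S,5R)-menthyloxy]oxolan-2-one F3.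
- LiAlH4 (THF, 0 °C) reduces ketone and acetal-lactone together to the tetraol (2R,3R)-2,3-bis[Ar(hydroxy)methyl]butane-1,4-diol (new carbinol as a mixture) F4.
- TBDPSCl and imidazole (2.2 equiv, DMF) silylate the two primary hydroxyls to give the diol F2, which is cyclodehydrated with catalytic p-TsOH as above. The sequence comes back to the route at 19.

Further compounds
F1 | step 5 | (4R,5R)-4-(2-Ar-1,3-dithian-2-yl)-5-[(1R,2S,5R)-menthyloxy]oxolan-2-one | O=C1O[C@@H](O[C@@H]2C[C@H](C)CC[C@H]2C(C)C)[C@H](C2(SCCCS2)c2cc(OC)c(OCc3ccccc3)c(OC)c2)C1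
F2 | step 9 | (1S,2R,3R)-1,4-di-Ar-2,3-bis(TBDPSO-methyl)butane-1,4-diol, C4 unassigned | CC(C)(C)[Si](c1ccccc1)(c1ccccc1)OC[C@H](C(O)c1cc(OC)c(OCc2ccccc2)c(OC)c1)[C@H](CO[Si](c1ccccc1)(c1ccccc1)C(C)(C)C)[C@H](O)c1cc(OC)c(OCc2ccccc2)c(OC)c1
F3 | step 8 | (3S,4R,5R)-3-[(S)-Ar(hydroxy)methyl]-4-(Ar-carbonyl)-5-[(1R,2S,5R)-menthyloxy]oxolan-2-one | O=C1O[C@@H](O[C@@H]2C[C@H](C)CC[C@H]2C(C)C)[C@H](C(=O)c2cc(OC)c(OCc3ccccc3)c(OC)c2)[C@H]1[C@H](O)c1cc(OC)c(OCc2ccccc2)c(OC)c1
F4 | step 8 | (2R,3R)-2,3-bis[Ar(hydroxy)methyl]butane-1,4-diol, one carbinol (S), the other unassigned | OC[C@H](C(O)c1cc(OC)c(OCc2ccccc2)c(OC)c1)[C@H](CO)[C@H](O)c1cc(OC)c(OCc2ccccc2)c(OC)c1
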